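The route numbering is as follows. The seven-membered ring is C1 (ester carbinol), C2, C3(Me)=C4, C5 (C=O), C6 (quaternary, Me), C10. The five-membered ring is C6, C7, C8, C9 (isopropyl carbinol), C10. Within the seven-membered ring, the C5 ketone, the C3=C4 alkene, the C2 methylene and the quaternary C6 form the retron of a ketene Cope rearrangement. The ring is therefore cut at C5–C6 and C3–C4, and C1–C3 is reconnected. One operation, a Wolff rearrangement followed by a [3,3] shift, forms both bonds, expands a cyclopropane into the cycloheptadienone and sets C6. The precursor is a cis-1-methyl-2-cyclopentenylcyclopropyl diazomethyl ketone. Its cyclopentene half (C1, C6 to C10) comes from (S)-terpinen-4-ol.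

Key step: step 9

Assumption: (S)-(+)-terpinen-4-ol is taken as purchasable in high enantiomeric purity; any (R)-enantiomer carried along becomes a separable diastereomer after the reagent-controlled cyclopropanation of step 6.

Step 1
Reactants: 1 (S)-(+)-terpinen-4-ol
Product: 2 (S)-terpinen-4-ol triethylsilyl ether
Conditions: Et3SiOTf, 2,6-lutidine, CH2Cl2, 0 °C to rt
Reagents that add atoms: triethylsilyl trifluoromethanesulfonate, CC[Si](CC)(CC)OS(=O)(=O)C(F)(F)F
Why: Silylation of a tertiary alcohol with a silyl triflate and a hindered pyridine base is routine and leaves the alkene and the stereocentre (future C9) untouched, and capping the oxygen before any carbonyl group exists rules out retro-aldol cleavage, hemiketal formation and lactonisation in steps 2 to 9.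

Step 2
Reactants: 2 (S)-terpinen-4-ol triethylsilyl ether
Product: 4 (3S)-6-oxo-3-(propan-2-yl)-3-(triethylsilyloxy)heptanal, via secondary ozonide 3 (not isolated)
Conditions: O3, CH2Cl2, −78 °C; then PPh3, −78 °C to rt
Reagents that add atoms: ozone, [O-][O+]=O
Why: Ozonolysis with reductive phosphine work-up cleaves the only C=C bond to the C6 methyl ketone and the C1 aldehyde under cold neutral conditions that a β-silyloxy aldehyde tolerates, and no stereocentre is touched.

Step 3
Reactants: 4 (3S)-6-oxo-3-(propan-2-yl)-3-(triethylsilyloxy)heptanal
Product: 5 (5R)-2-methyl-5-(propan-2-yl)-5-(triethylsilyloxy)cyclopent-1-ene-1-carbaldehyde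
Conditions: piperidine (0.5 equiv), AcOH (0.5 equiv), 4 Å molecular sieves, toluene, 60 °C
Reagents that add atoms: none
Why: Amine-catalysed intramolecular aldol condensation (5-enolexo): piperidine forms an enamine only with the aldehyde, its α-carbon C10 attacks the C6 ketone in a ring closure favoured by the fully substituted C9, and the new free C6 hydroxyl is lost in preference to the silyl-capped C9 oxygen, so the C10=C6 enal forms with C9 intact.

Step 4
Reactants: 5 (5R)-2-methyl-5-(propan-2-yl)-5-(triethylsilyloxy)cyclopent-1-ene-1-carbaldehyde; 6 methyl 2-[bis(2,2,2-trifluoroethoxy)phosphoryl]propanoate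
Product: 7 methyl (2Z)-2-methyl-3-[(5R)-2-methyl-5-(propan-2-yl)-5-(triethylsilyloxy)cyclopent-1-en-1-yl]prop-2-enoate
Conditions: KN(SiMe3)2, 18-crown-6, THF, −78 °C to −40 °C
Reagents that add atoms: none
Why: Still–Gennari olefination: with the electron-poor trifluoroethyl phosphonate and a crown-complexed potassium ion the kinetic adduct collapses before it can equilibrate, which places the ester cis to the cyclopentenyl group (Z), the geometry needed for a cis cyclopropane, while the soft anion adds to the aldehyde at −78 °C faster than it can deprotonate the γ positions.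

Step 5
Reactants: 7 methyl (2Z)-dienoate
Product: 8 (2Z)-2-methyl-3-[(5R)-2-methyl-5-(propan-2-yl)-5-(triethylsilyloxy)cyclopent-1-en-1-yl]prop-2-en-1-ol
Conditions: i-Bu2AlH (2.5 equiv), CH2Cl2, −78 °C; aq potassium sodium tartrate
Reagents that add atoms: none
Why: 1,2-Reduction of the conjugated ester with i-Bu2AlH at low temperature gives the allylic alcohol without change of alkene geometry or loss of the silyl ether.

Step 6
Reactants: 8 (2Z)-allylic alcohol
Product: 9 {(1S,2R)-1-methyl-2-[(5R)-2-methyl-5-(propan-2-yl)-5-(triethylsilyloxy)cyclopent-1-en-1-yl]cyclopropyl}methanol (route numbering 3S,1R,9R; CH2OH cis to the cyclopentenyl group)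
Conditions: Et2Zn, CH2I2, DME, CH2Cl2, −10 °C; then 8 and (4R,5R)-2-butyl-N,N,N',N'-tetramethyl-1,3,2-dioxaborolane-4,5-dicarboxamide (1.2 equiv), −10 °C to rt
Reagents that add atoms: diiodomethane, ICI
Why: Charette asymmetric Simmons–Smith cyclopropanation: the zinc alkoxide of 8, bound to the chiral dioxaborolane, receives CH2 stereospecifically (Z alkene to cis cyclopropane) and only at the allylic C3=C1 bond, the (4R,5R) ligand being the enantiomer whose established facial preference gives 3S and 1R, and because C9 is already fixed any facial isomer is a diastereomer that can be removed by chromatography.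

Step 7
Reactants: 9 cis-cyclopropylmethanol
Product: 11 (1S,2S)-1-methyl-2-[(5R)-2-methyl-5-(propan-2-yl)-5-(triethylsilyloxy)cyclopent-1-en-1-yl]cyclopropane-1-carboxylic acid, via cyclopropanecarbaldehyde 10 (not isolated)
Conditions: TEMPO (0.2 equiv), PhI(OAc)2, CH2Cl2, rt; then t-BuOH/H2O, 2-methyl-2-butene, NaH2PO4, NaClO2, 0 °C to rt
Reagents that add atoms: sodium chlorite, [Na+].[O-]Cl=O
Why: Oxoammonium (TEMPO/PhI(OAc)2) oxidation followed in the same flask by Pinnick oxidation converts the primary alcohol into the acid at near-neutral pH, the alkene scavenger shielding the tetrasubstituted C10=C6 bond from HOCl, the quaternary C3 excluding epimerisation, and the telescoping leaving the cis-vinylcyclopropyl aldehyde no time for a retro-Claisen drift.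

Step 8
Reactants: 11 cis-cyclopropanecarboxylic acid; 12 (trimethylsilyl)diazomethane
Product: 14 2-diazo-1-{(1S,2S)-1-methyl-2-[(5R)-2-methyl-5-(propan-2-yl)-5-(triethylsilyloxy)cyclopent-1-en-1-yl]cyclopropyl}ethan-1-one, via acid chloride 13 (not isolated)
Conditions: 1-chloro-N,N,2-trimethylprop-1-en-1-amine, CH2Cl2, 0 °C to rt; then Me3SiCHN2 (3 equiv), THF/MeCN, 0 °C to rt
Reagents that add atoms: 1-chloro-N,N,2-trimethylprop-1-en-1-amine, CC(C)=C(Cl)N(C)C (supplies only the chlorine of 13)
Why: Acid chloride formation with the Ghosez chloroenamine liberates no HCl and so spares the tertiary allylic silyl ether, and C-acylation of (trimethylsilyl)diazomethane with loss of the silyl group (first half of an Arndt–Eistert sequence) gives the diazomethyl ketone without touching C1 or the non-enolisable C3.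

Step 9
Reactants: 14 cis-1-methyl-2-cyclopentenylcyclopropyl diazomethyl ketone
Product: 16 (6S,9R)-hydroazulene dienone 9-O-triethylsilyl ether (C5 ketone; C3=C4 and C1=C10 alkenes; methyl on C3 and C6; isopropyl on C9), via cyclopropyl ketene 15 (not isolated)
Conditions: hν (300 nm lamps, Pyrex), dry degassed THF (0.01 M), 25 °C until 14 is consumed; then 45 °C in the dark
Reagents that add atoms: none
Why: Light expels N2 from the s-cis diazoketone while C3 shifts with retention from the carbonyl carbon (the future C5) to the diazo carbon (C4), which gives ketene 15 with its C4=C5 bond and the C10=C6 bond held cis on the three-membered ring. A boat-shaped [3,3] shift then joins the electrophilic sp carbon C5 to the electron-rich C6, breaks the strained C1–C3 bond and leaves the π bonds at C3=C4 and C1=C10. The closest known reaction type is the tandem Wolff/Cope rearrangement of 2-vinylcyclopropyl diazomethyl ketones to fused cyclohepta-2,5-dienones, a ketene version of the cis-divinylcyclopropane rearrangement, and the only stretch here is that the accepting alkene carbon is fully substituted. The seven-membered ring C1–C2–C3–C4–C5–C6–C10 is closed by sigmatropic ring expansion of the cyclopropane (three to seven atoms), not by end-to-end cyclisation of a chain. C6, the one new stereocentre, is controlled by the cyclopropane configuration set in step 6, because only the rotamer with both π bonds folded over C2 can react and it presents a single face of C10=C6 to C5, placing C5 anti and the methyl group syn to the C9 oxygen (6S). The step needs this facial selectivity and a Cope shift that outruns dimerisation or capture of the ketene, and the substrate provides for both through the cis geometry, the silyl cap on the C9 oxygen (no internal nucleophile), the small steric demand of the sp terminus and the bulky C9 centre that turns C6 rather than itself over the ring.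

Step 10
Reactants: 16 hydroazulene dienone triethylsilyl ether
Product: 17 (6S,9R)-9-hydroxy hydroazulene dienone
Conditions: Bu4NF/AcOH (1:1), THF, 0 °C to rt
Reagents that add atoms: none
Why: Fluoride desilylation buffered with acetic acid cleaves the triethylsilyl ether close to neutrality, which avoids both base-induced migration of the C1=C10 bond through the doubly allylic C2 methylene and acid ionisation of the tertiary allylic alcohol.

Step 11
Reactants: 17 9-hydroxy hydroazulene dienone
Product: 18 (1R,6S,9R,10S)-1,10-epoxide of 17 (oxirane oxygen syn to the C9 hydroxyl and the C6 methyl)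
Conditions: VO(acac)2 (5 mol %), t-BuOOH (decane), CH2Cl2, 0 °C to rt
Reagents that add atoms: tert-butyl hydroperoxide, CC(C)(C)OO
Why: Hydroxyl-directed epoxidation with VO(acac)2 and t-BuOOH: the C9 alkoxide carries the vanadium-bound peroxide to the adjacent C1=C10 bond on its own face, which sets C1 as R (and C10–O syn to the C9 oxygen and the C6 methyl), and the electron-poor remote C3=C4 enone bond is ignored.

Step 12
Reactants: 18 epoxy alcohol
Product: 19 (1R,6S,9R,10S)-1,9-dihydroxy enone (trans-fused; C10–H anti to the C6 methyl)
Conditions: Cp2TiCl2 (3 equiv), Mn dust, THF, rt; then 18, 1,4-cyclohexadiene (15 equiv), THF, 0 °C to rt; aq NaH2PO4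
Reagents that add atoms: none
Why: Nugent–RajanBabu reductive epoxide opening as known for trisubstituted 2,3-epoxy alcohols: Cp2TiCl (trivalent titanium) cleaves the C10–O bond homolytically toward the tertiary radical and leaves the C1–O bond and its configuration intact, 1,4-cyclohexadiene then delivers hydrogen to the face opposite the bulky C1 titanoxy group, the C6 methyl and the C9 oxygen to give the trans ring fusion (10S), and the radical course avoids the semipinacol shift of the isopropyl group that a Lewis acid would trigger.

Step 13
Reactants: 20 vanillic acid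
Product: 22 4-(tert-butyldimethylsilyloxy)-3-methoxybenzoic acid, via bis-silylated vanillate 21 (not isolated)
Conditions: t-BuMe2SiCl (2.3 equiv), imidazole, DMF, rt; then THF/H2O/AcOH, rt
Reagents that add atoms: tert-butyldimethylsilyl chloride, CC(C)(C)[Si](C)(C)Cl
Why: Exhaustive silylation followed by mild aqueous acid exploits the much greater lability of a silyl ester compared with an aryl silyl ether, so only the phenol stays protected.

Step 14
Reactants: 19 1,9-dihydroxy enone; 22 4-(tert-butyldimethylsilyloxy)-3-methoxybenzoic acid
Product: 23 C1 ester of 19 with O-silylated vanillic acid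
Conditions: N,N'-dicyclohexylcarbodiimide, 4-(dimethylamino)pyridine, CH2Cl2, rt
Reagents that add atoms: none
Why: Steglich esterification: the acylpyridinium ion formed from 22 acylates the secondary C1 hydroxyl with retention while the tertiary C9 hydroxyl is too hindered to compete, and the mild base does not provoke vinylogous elimination across C1–C2.

Step 15
Reactants: 23 silyl-protected ester
Product: 24 (3R,3aS,4R,8aS)-3-hydroxy-6,8a-dimethyl-8-oxo-3-(propan-2-yl)-1,2,3,3a,4,5,8,8a-octahydroazulen-4-yl 4-hydroxy-3-methoxybenzoate (route numbering 9R,10S,1R,6S)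
Conditions: HF·pyridine, pyridine, THF, 0 °C
Reagents that add atoms: none
Why: Fluoride cleavage of the aryl silyl ether under slightly acidic conditions is fast and avoids basic media, in which the C1 acyloxy group could leave by vinylogous E1cB elimination, so ester, enone and tertiary alcohol survive and all four stereocentres stay as set.

Compound list
1 | (S)-(+)-terpinen-4-ol | CC1=CC[C@](O)(C(C)C)CC1 | starting material
2 | (S)-terpinen-4-ol triethylsilyl ether | CC1=CC[C@](O[Si](CC)(CC)CC)(C(C)C)CC1 | intermediate
3 | secondary ozonide of 2 (ozonide carbons unassigned, irrelevant) | CC12CC[C@@](O[Si](CC)(CC)CC)(C(C)C)CC(OO1)O2 | intermediate (not isolated)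
4 | (3S)-6-oxo-3-(propan-2-yl)-3-(triethylsilyloxy)heptanal | CC(=O)CC[C@@](O[Si](CC)(CC)CC)(C(C)C)CC=O | intermediate
5 | (5R)-2-methyl-5-(propan-2-yl)-5-(triethylsilyloxy)cyclopent-1-ene-1-carbaldehyde | O=CC1=C(C)CC[C@@]1(O[Si](CC)(CC)CC)C(C)C | intermediate
6 | methyl 2-[bis(2,2,2-trifluoroethoxy)phosphoryl]propanoate | COC(=O)C(C)P(=O)(OCC(F)(F)F)OCC(F)(F)F | starting material
7 | methyl (2Z)-dienoate | COC(=O)/C(C)=C\C1=C(C)CC[C@@]1(O[Si](CC)(CC)CC)C(C)C | intermediate
8 | (2Z)-allylic alcohol | OC/C(C)=C\C1=C(C)CC[C@@]1(O[Si](CC)(CC)CC)C(C)C | intermediate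
9 | cis-cyclopropylmethanol (3S,1R,9R) | OC[C@@]1(C)C[C@H]1C2=C(C)CC[C@@]2(O[Si](CC)(CC)CC)C(C)C | intermediate
10 | cis-cyclopropanecarbaldehyde | O=C[C@@]1(C)C[C@H]1C2=C(C)CC[C@@]2(O[Si](CC)(CC)CC)C(C)C | intermediate (not isolated)
11 | cis-cyclopropanecarboxylic acid | OC(=O)[C@@]1(C)C[C@H]1C2=C(C)CC[C@@]2(O[Si](CC)(CC)CC)C(C)C | intermediate
12 | (trimethylsilyl)diazomethane | C[Si](C)(C)C=[N+]=[N-] | starting material
13 | cis-cyclopropanecarbonyl chloride | ClC(=O)[C@@]1(C)C[C@H]1C2=C(C)CC[C@@]2(O[Si](CC)(CC)CC)C(C)C | intermediate (not isolated)
14 | cis-1-methyl-2-cyclopentenylcyclopropyl diazomethyl ketone | [N-]=[N+]=CC(=O)[C@@]1(C)C[C@H]1C2=C(C)CC[C@@]2(O[Si](CC)(CC)CC)C(C)C | intermediate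
15 | cis-2-cyclopentenylcyclopropyl ketene | O=C=C[C@@]1(C)C[C@H]1C2=C(C)CC[C@@]2(O[Si](CC)(CC)CC)C(C)C | intermediate (not isolated)
16 | (6S,9R)-hydroazulene dienone 9-O-triethylsilyl ether | O=C1C=C(C)CC=C2[C@](O[Si](CC)(CC)CC)(C(C)C)CC[C@]12C | intermediate
17 | (6S,9R)-9-hydroxy hydroazulene dienone | O=C1C=C(C)CC=C2[C@](O)(C(C)C)CC[C@]12C | intermediate
18 | (1R,6S,9R,10S)-1,10-epoxy alcohol | O=C1C=C(C)C[C@H]2O[C@]23[C@](O)(C(C)C)CC[C@]13C | intermediate
19 | (1R,6S,9R,10S)-1,9-dihydroxy enone | O[C@@H]1CC(C)=CC(=O)[C@@]2(C)CC[C@@](O)(C(C)C)[C@H]12 | intermediate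
20 | vanillic acid | COc1cc(C(=O)O)ccc1O | starting material
21 | tert-butyldimethylsilyl 4-(tert-butyldimethylsilyloxy)-3-methoxybenzoate | COc1cc(C(=O)O[Si](C)(C)C(C)(C)C)ccc1O[Si](C)(C)C(C)(C)C | intermediate (not isolated)
22 | 4-(tert-butyldimethylsilyloxy)-3-methoxybenzoic acid | COc1cc(C(=O)O)ccc1O[Si](C)(C)C(C)(C)C | intermediate
23 | silyl-protected C1 vanillate | COc1cc(C(=O)O[C@@H]2CC(C)=CC(=O)[C@@]3(C)CC[C@@](O)(C(C)C)[C@H]23)ccc1O[Si](C)(C)C(C)(C)C | intermediate
24 | CNP0136950.1 | COc1cc(C(=O)O[C@@H]2CC(C)=CC(=O)[C@@]3(C)CC[C@@](O)(C(C)C)[C@H]23)ccc1O | target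

Total step count: 15.
Longest linear sequence: 14 (steps 1 to 12, then 14 and 15, from 1).

Steps most likely to fail

Step 9. The sigmatropic shift may be slower than the other reactions open to a free ketene.
- The C6 methyl group is the inward-pointing substituent of the boat and is pressed against the C2 methylene.
- Dimerisation, capture by traces of water or photodecarbonylation of the waiting ketene may therefore compete.
- A light-driven 1,3-acyl shift in the product may also erode the outcome.

The fallback sets out from 14 and returns at 17. It replaces the ketene by a heat-tolerant enol ether, so the Cope step can be forced thermally. Irradiation of 14 in MeOH (Arndt–Eistert homologation) gives the homologated methyl ester F1. Reduction with i-Bu2AlH at −78 °C gives the homologated aldehyde F2. Treatment with t-BuMe2SiOTf/Et3N gives the silyl enol ether F3 as an E/Z mixture, and both isomers are usable. Heating in toluene or xylene (110 to 140 °C, base-washed glass) drives the siloxy-divinylcyclopropane rearrangement to the C5 silyl ether F4, with the same transfer of chirality from the cyclopropane to C6. Bu4NF then removes both silyl groups to give the diol F5. MnO2 oxidises only its secondary allylic C5 hydroxyl, and this gives 17.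

Step 12. The C10 radical is flanked by two fully substituted carbons, so hydrogen transfer to it may be slow or may come from the wrong face and give cis fusion. A long-lived radical may also suffer a 1,2-acyl shift of C5, and excess Cp2TiCl may reduce the enone.

The fallback sets out from 17 and returns at 19. It sets C10 by equilibration instead of by radical capture. DBU in toluene moves the C1=C10 bond into conjugation through the C2 dienolate and gives the conjugated 2,4-dienone F6. In F6 the epimerisable C10–H should settle trans to the C6 methyl, because C1 then avoids the isopropyl group. Epoxidation of the distal, more electron-rich C1=C2 bond with mCPBA/NaHCO3, guided by hydrogen bonding to the homoallylic C9 hydroxyl, gives the γ,δ-epoxy enone F7. This alkenyl oxirane is hydrogenolysed with formate under zerovalent palladium catalysis (Pd2(dba)3·CHCl3, PBu3, HCO2H, Et3N, dioxane). Hydride is delivered to C2, the C1–O bond and the C3=C4 enone are kept, and the product is 19.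

Step 3. The enamine, or the dienamine of the product, may expel the β-silyloxy group. Loss of the C9 oxygen, and with it the only stereocentre, would then compete with the wanted dehydration at C6.

The fallback sets out from 4 and returns at 5. It separates bond formation from dehydration and tells the two β-oxygens apart by leaving-group quality. (S)-Proline in DMSO at rt stops at the aldol stage and gives the hydroxy aldehyde F8, whose new centres at C6 and C10 are irrelevant. (CF3CO)2O/pyridine acylates its only free hydroxyl to give the trifluoroacetate F9. DBU at 0 °C then removes C10–H and expels trifluoroacetate (E1cB), a far better leaving group than the silanolate, to give 5.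

Further compounds
F1 | step 9 | homologated methyl ester (cyclopropane and C9 as in 14) | COC(=O)C[C@@]1(C)C[C@H]1C2=C(C)CC[C@@]2(O[Si](CC)(CC)CC)C(C)C
F2 | step 9 | homologated aldehyde | O=CC[C@@]1(C)C[C@H]1C2=C(C)CC[C@@]2(O[Si](CC)(CC)CC)C(C)C
F3 | step 9 | tert-butyldimethylsilyl enol ether of F2 (E/Z mixture) | CC(C)(C)[Si](C)(C)OC=C[C@@]1(C)C[C@H]1C2=C(C)CC[C@@]2(O[Si](CC)(CC)CC)C(C)C
F4 | step 9 | C5 silyl ether of the hydroazulene diene (C5 unassigned, removed on oxidation) | CC(C)(C)[Si](C)(C)OC1C=C(C)CC=C2[C@](O[Si](CC)(CC)CC)(C(C)C)CC[C@]12C
F5 | step 9 | hydroazulene diene 5,9-diol | OC1C=C(C)CC=C2[C@](O)(C(C)C)CC[C@]12C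
F6 | step 12 | trans-fused conjugated 2,4-dienone | O=C1C=C(C)C=C[C@H]2[C@](O)(C(C)C)CC[C@]12C
F7 | step 12 | C1–C2 epoxide of F6 (oxygen syn to the C9 hydroxyl) | O=C1C=C(C)[C@H]3O[C@H]3[C@H]2[C@](O)(C(C)C)CC[C@]12C
F8 | step 3 | aldol adduct, 2-hydroxy-2-methyl-5-(propan-2-yl)-5-(triethylsilyloxy)cyclopentane-1-carbaldehyde | O=CC1C(C)(O)CC[C@@]1(O[Si](CC)(CC)CC)C(C)C
F9 | step 3 | trifluoroacetate of F8 | O=CC1C(C)(OC(=O)C(F)(F)F)CC[C@@]1(O[Si](CC)(CC)CC)C(C)C
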